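**Plan**

1. Locants used here: ring C = C1(CO2H)=C2–C3(OH)–C4–C12–C11(OH); ring D = C4–C5–C6–C13–C12; ring A = C6–C7(octyl)–C8–C13; ring B = C8–C9=C10–C11–C12–C13.
2. Cuts in ring C: C1–C11 (iodide-triggered aldol of a ynoate onto a C11 ketone) and C2–C3 (alkynylation of a C3 aldehyde). The C9=C10/C11–OH pattern of ring B goes back to a C9 ketone (Wharton transposition of an epoxy ketone).
3. Cut in ring D: C4 carries the oxygenated carbon C3 as its only carbon outside the cyclopentane. Ring D with C3 is therefore the product of a Wolff ring contraction of the six-membered ketone ring C3(=O)–C4–C5–C6–C13–C12, with C3 extruded as the carboxyl carbon.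
4. Cuts in ring A: C6–C13 and C7–C8 of that 6-4-6 tricycle, by an intramolecular enone–alkene [2+2] photocycloaddition of a 4-substituted cyclohexenone made by Michael/aldol annulation.
5. Forward order: ring B, then ring A together with the six-membered forerunner of ring D, then contraction to ring D, then transposition in ring B, then ring C.
6. Stereochemistry: C12 from the prolinol ether catalyst; C13, C8, C6 and C7 from the C12 tether in the [2+2] step; C4 by equilibration after the contraction; C3 from the ProPhenol alkynylation; C11 from the C4 tether in the closure of ring C.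

Key step: step 11

Remark on the chemistry: the sense of induction of the two chiral catalysts (steps 5 and 15) is assigned from the usual enamine-shielding and ProPhenol models; if either proved opposite, the antipodal catalyst would be used. Compounds 1, 3, 7 and 23 are taken as commercial.

**Route**

Step 1
Reactants: 1 (E)-undec-2-en-1-ol
Product: 2 (E)-1-bromoundec-2-ene
Conditions: PBr3, pyridine (cat.), Et2O, −10 to 0 °C
Reagents that add atoms: phosphorus tribromide, BrP(Br)Br
Why: Bromination of the primary allylic alcohol through its phosphite ester (SN2 by bromide) should keep the E double bond and give the electrophile for the chain; no stereocentre is formed.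

Step 2
Reactants: 3 ethyl acetoacetate; 2 (E)-1-bromoundec-2-ene
Product: 4 ethyl (E)-3-oxopentadec-6-enoate
Conditions: NaH, THF, 0 °C; n-BuLi, 0 °C; then 2, 0 °C to rt; aq. work-up
Reagents that add atoms: none
Why: γ-Alkylation of the acetoacetate dianion, whose terminal carbanion is the more reactive site, should join C4–C5 by SN2 on the allylic bromide; no stereocentre is formed.

Step 3
Reactants: 4 ethyl (E)-3-oxopentadec-6-enoate
Product: 5 ethyl 2-[2-((E)-dodec-3-en-1-yl)-1,3-dioxolan-2-yl]acetate
Conditions: HOCH2CH2OH, p-TsOH (cat.), toluene, reflux (Dean–Stark)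
Reagents that add atoms: ethylene glycol, OCCO
Why: Acid-catalysed ketalisation with removal of water should mask the C3 ketone, so that C12 later has a single carbonyl neighbour and C3 carries no stereocentre.

Step 4
Reactants: 5 ethyl 2-[2-((E)-dodec-3-en-1-yl)-1,3-dioxolan-2-yl]acetate
Product: 6 2-[2-((E)-dodec-3-en-1-yl)-1,3-dioxolan-2-yl]acetaldehyde
Conditions: iBu2AlH, toluene, −78 °C; aq. potassium sodium tartrate
Reagents that add atoms: none
Why: Partial reduction of the ester should stop at the aldehyde because the aluminium hemiacetal is stable at −78 °C.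

Step 5
Reactants: 6 2-[2-((E)-dodec-3-en-1-yl)-1,3-dioxolan-2-yl]acetaldehyde; 7 methyl vinyl ketone
Product: 9 (S)-4-[2-((E)-dodec-3-en-1-yl)-1,3-dioxolan-2-yl]cyclohex-2-en-1-one, via keto aldehyde 8 (not isolated)
Conditions: (R)-2-[methoxy(diphenyl)methyl]pyrrolidine (cat.), ethyl 3,4-dihydroxybenzoate (cat.), 7 (neat), 4 °C; then LiOH, iPrOH, rt
Reagents that add atoms: none
Why: Enamine-catalysed Michael addition of the aldehyde to the enone followed by intramolecular aldol condensation (Robinson-type annulation) should build ring B as the enone, with C12 set by the catalyst shielding one face of the enamine.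

Step 6
Reactants: 9 (S)-4-[2-((E)-dodec-3-en-1-yl)-1,3-dioxolan-2-yl]cyclohex-2-en-1-one
Product: 10 6-4-6 tricyclic C9 ketone with C3 ethylene ketal
Conditions: hν (366 nm), CH2Cl2 (degassed, dilute), rt
Reagents that add atoms: none
Why: Intramolecular enone–alkene [2+2] photocycloaddition through the triplet enone should form C13–C6 first (six-membered ring, no five-membered alternative) and then C8–C7; the C12 tether delivers the alkene to its own face so that H-12, H-13 and H-8 end cis, and the E-alkene with closure of the biradical on the open side places octyl exo on C7.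

Step 7
Reactants: 10 6-4-6 tricyclic C9 ketone with C3 ethylene ketal
Product: 12 tricyclic enone (C9=O and C10=C11), via silyl enol ether 11 (not isolated)
Conditions: LiN(iPr)2, Me3SiCl, THF, −78 °C; then Pd(OAc)2, MeCN, rt
Reagents that add atoms: none
Why: Saegusa–Ito oxidation: kinetic enolisation should go to the C10 methylene and not to the cyclobutane methine C8, and Pd(OAc)2 then gives the C10=C11 enone by β-hydride elimination; no stereocentre is formed.

Step 8
Reactants: 12 tricyclic enone (C9=O and C10=C11)
Product: 13 epoxy ketone (C9=O and C10–C11 epoxide) with C3 ketal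
Conditions: 30% H2O2, NaOH, MeOH, 0 °C
Reagents that add atoms: hydrogen peroxide, OO
Why: Weitz–Scheffer nucleophilic epoxidation should take place on the convex face, anti to the C3 dioxolane; the two new centres are temporary, since C10 becomes sp2 in step 12 and C11 a ketone in step 14.

Step 9
Reactants: 13 epoxy ketone (C9=O and C10–C11 epoxide) with C3 ketal
Product: 14 epoxy diketone (C9=O and C3=O)
Conditions: pyridinium p-toluenesulfonate (cat.), acetone/H2O, 55 °C
Reagents that add atoms: water, O
Why: Mild acid hydrolysis of the dioxolane should free the C3 ketone of the six-membered ring while the electron-poor epoxy ketone is left alone.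

Step 10
Reactants: 14 epoxy diketone (C9=O and C3=O)
Product: 16 C4-diazo C3-ketone, via trifluoroacetyl ketone 15 (not isolated)
Conditions: LiN(SiMe3)2, THF, −78 °C; CF3CO2CH2CF3; then MeSO2N3, Et3N, H2O, MeCN, rt
Reagents that add atoms: methanesulfonyl azide, CS(=O)(=O)N=[N+]=[N-]
Why: Detrifluoroacetylative diazo transfer (Regitz type): the kinetic enolate should form at the C4 methylene, because the C9 ketone is flanked only by the epoxide carbon C10 and the cyclobutane methine C8, and the activated 1,3-dicarbonyl then accepts the diazo group at C4.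

Step 11
Reactants: 16 C4-diazo C3-ketone
Product: 19 ring-contracted methyl ester (CO2Me on C4 trans to C11), via ketene 17 (not isolated), via C4-epimeric ester 18 (not isolated)
Conditions: hν (365 nm), MeOH, rt; then NaOMe (cat.), MeOH, 0 °C to rt
Reagents that add atoms: methanol, CO
Why: Irradiation of the cyclic α-diazo ketone (locked s-cis) should expel N2 with 1,2-shift of the ring-fusion carbon C12 from the carbonyl carbon C3 to the carbene carbon C4 (photochemical Wolff rearrangement, the classical ring contraction of 2-diazocyclohexanones), so that the six-membered ring C3–C4–C5–C6–C13–C12 becomes the cyclopentane C4–C5–C6–C13–C12 and C3 leaves the ring as a ketene carbon that methanol captures as the ester. Ring D is thus closed by migration and not by cyclisation, with retention at the migrating C12, and the cis-fused cyclobutane and ring B are untouched. The only new stereocentre, C4, is first set by protonation of the ester enol and is then equilibrated with NaOMe to the exo ester trans to the C11 branch on C12, which is the configuration needed for the trans C/D ring fusion. The step needs chemoselective excitation of the diazo ketone beside the epoxy ketone, which light of 365 nm should secure, and rearrangement ahead of C–H insertion, which the s-cis geometry and the protic medium favour. The epoxy ketone serves here as a ring B carbonyl that cannot enolise towards C10 and carries no free hydroxyl that could trap the ketene.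

Step 12
Reactants: 19 ring-contracted methyl ester (CO2Me on C4 trans to C11)
Product: 20 allylic alcohol ester (C9=C10 and C11–OH)
Conditions: N2H4·H2O, AcOH (cat.), MeOH, 0 °C to rt
Reagents that add atoms: none
Why: Wharton transposition: the hydrazone of the epoxy ketone should fragment with loss of N2 to the C9=C10 alkene and the C11 alcohol, whose configuration follows from the epoxide and is erased in step 14.

Step 13
Reactants: 20 allylic alcohol ester (C9=C10 and C11–OH)
Product: 21 hydroxy aldehyde (C3 = CHO)
Conditions: iBu2AlH, CH2Cl2, −78 °C; aq. potassium sodium tartrate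
Reagents that add atoms: none
Why: Partial reduction of the methyl ester at −78 °C should give the C3 aldehyde; the trans relation of C3 and C11 on ring D prevents lactol formation.

Step 14
Reactants: 21 hydroxy aldehyde (C3 = CHO)
Product: 22 enone aldehyde (C11=O with C9=C10 and C3 = CHO)
Conditions: MnO2, CH2Cl2, rt
Reagents that add atoms: none
Why: MnO2 oxidises the allylic alcohol chemoselectively to the C11 enone and should leave the aldehyde alone.

Step 15
Reactants: 22 enone aldehyde (C11=O with C9=C10 and C3 = CHO); 23 methyl propiolate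
Product: 25 silyl ether ynoate ((S)-C3–OSiMe3 with C2≡C1–CO2Me), via propargylic zinc alkoxide 24 (not isolated)
Conditions: Me2Zn, (R,R)-ProPhenol (cat.), Ph3PO (cat.), toluene, 4 °C; then Me3SiCl, Et3N, 0 °C
Reagents that add atoms: chlorotrimethylsilane, C[Si](C)(C)Cl
Why: Catalytic asymmetric addition of the zinc alkynylide to the aldehyde (the ketone is inert to alkynylzinc) should make C2–C3 and set the (S)-carbinol at C3 under catalyst control; silylation in the flask removes the proton that would quench the allenolate of step 16.

Step 16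
Reactants: 25 silyl ether ynoate ((S)-C3–OSiMe3 with C2≡C1–CO2Me)
Product: 26 tetracyclic vinyl iodide (ring C closed with C2–I and C11–OH)
Conditions: MgI2, CH2Cl2, 0 °C to rt
Reagents that add atoms: magnesium iodide, [Mg+2].[I-].[I-]
Why: Proposed new method: iodide from MgI2 should add to the ynoate β-carbon C2 to give a magnesium allenolate whose α-carbon C1 is held by the C4 tether over the β-face of the C11 ketone, so that a 6-(enolexo)-exo-trig aldol addition closes ring C, makes C1–C11 and sets C11 with OH cis to H-12 (cis B/C fusion, as in aldol closures that give angular carbinols); the closest known reaction types are the iodide-triggered Morita–Baylis–Hillman (halo-aldol) reaction of alkynoates with aldehydes and the intramolecular iodo-aldol cyclisation of enoate ketones, neither shown for a ynoate that closes an endocyclic alkene onto a ketone.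

Step 17
Reactants: 26 tetracyclic vinyl iodide (ring C closed with C2–I and C11–OH)
Product: 27 tetracyclic methyl ester with C3–OSiMe3
Conditions: Pd(PPh3)4 (cat.), Bu3SnH, THF, rt
Reagents that add atoms: none
Why: Palladium-catalysed hydrodeiodination (oxidative addition of the β-iodo enoate, hydride transfer from tin, reductive elimination) should replace iodine at C2 by hydrogen without touching the other alkene or any stereocentre.

Step 18
Reactants: 27 tetracyclic methyl ester with C3–OSiMe3
Product: 28 CNP0106718.3 (target acid)
Conditions: LiOH, THF/MeOH/H2O, rt; then aq. HCl to pH 3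
Reagents that add atoms: lithium hydroxide, [Li+].[OH-]
Why: Saponification of the methyl ester with concurrent cleavage of the labile trimethylsilyl ether should give the dihydroxy acid; no stereocentre is affected.

**Compound list**

1 | (E)-undec-2-en-1-ol | CCCCCCCC/C=C/CO | starting material
2 | (E)-1-bromoundec-2-ene | CCCCCCCC/C=C/CBr | intermediate
3 | ethyl acetoacetate | CCOC(=O)CC(C)=O | starting material
4 | ethyl (E)-3-oxopentadec-6-enoate | CCCCCCCC/C=C/CCC(=O)CC(=O)OCC | intermediate
5 | ethyl 2-[2-((E)-dodec-3-en-1-yl)-1,3-dioxolan-2-yl]acetate | CCCCCCCC/C=C/CCC1(OCCO1)CC(=O)OCC | intermediate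
6 | 2-[2-((E)-dodec-3-en-1-yl)-1,3-dioxolan-2-yl]acetaldehyde | CCCCCCCC/C=C/CCC1(OCCO1)CC=O | intermediate
7 | methyl vinyl ketone | CC(=O)C=C | starting material
8 | (S)-2-[2-((E)-dodec-3-en-1-yl)-1,3-dioxolan-2-yl]-5-oxohexanal | CCCCCCCC/C=C/CCC1(OCCO1)[C@H](C=O)CCC(C)=O | intermediate (not isolated)
9 | (S)-4-[2-((E)-dodec-3-en-1-yl)-1,3-dioxolan-2-yl]cyclohex-2-en-1-one | CCCCCCCC/C=C/CCC1(OCCO1)[C@@H]2C=CC(=O)CC2 | intermediate
10 | 6-4-6 tricyclic ketone: C9=O in ring B, cyclobutane A, six-membered ring C3–C4–C5–C6–C13–C12 with C3 ethylene ketal; H-8, H-13, H-12 cis; octyl on C7 exo | CCCCCCCC[C@H]1[C@@H]2C(=O)CC[C@H]3[C@@H]2[C@@H]1CCC34OCCO4 | intermediate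
11 | trimethylsilyl enol ether of 10 (C9–OSiMe3, C9=C10) | CCCCCCCC[C@H]1[C@@H]2C(O[Si](C)(C)C)=CC[C@H]3[C@@H]2[C@@H]1CCC34OCCO4 | intermediate (not isolated)
12 | tricyclic enone (C9=O, C10=C11), C3 ketal | CCCCCCCC[C@H]1[C@@H]2C(=O)C=C[C@H]3[C@@H]2[C@@H]1CCC34OCCO4 | intermediate
13 | epoxy ketone (C9=O, C10–C11 epoxide on the face of H-12), C3 ketal | CCCCCCCC[C@H]1[C@@H]2C(=O)[C@H]5O[C@H]5[C@H]3[C@@H]2[C@@H]1CCC34OCCO4 | intermediate
14 | epoxy diketone (C9=O, C3=O) | CCCCCCCC[C@H]1[C@@H]2C(=O)[C@H]5O[C@H]5[C@H]3[C@@H]2[C@@H]1CCC3=O | intermediate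
15 | C4-trifluoroacetyl derivative of 14 | CCCCCCCC[C@H]1[C@@H]2C(=O)[C@H]5O[C@H]5[C@H]3[C@@H]2[C@@H]1CC(C(=O)C(F)(F)F)C3=O | intermediate (not isolated)
16 | C4-diazo C3-ketone (α-diazo ketone in the six-membered ring) | CCCCCCCC[C@H]1[C@@H]2C(=O)[C@H]5O[C@H]5[C@H]3[C@@H]2[C@@H]1CC(=[N+]=[N-])C3=O | intermediate
17 | ketene (C4=C3=O) on the contracted cyclopentane D | CCCCCCCC[C@H]1[C@@H]2C(=O)[C@H]5O[C@H]5[C@H]3[C@@H]2[C@@H]1CC3=C=O | intermediate (not isolated)
18 | C4 epimer of 19 (CO2Me cis to C11) | CCCCCCCC[C@H]1[C@@H]2C(=O)[C@H]5O[C@H]5[C@H]3[C@@H]2[C@@H]1C[C@H]3C(=O)OC | intermediate (not isolated)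
19 | 4-6-5 tricyclic methyl ester: cyclopentane D with CO2Me on C4 trans to C11; epoxy ketone in ring B | CCCCCCCC[C@H]1[C@@H]2C(=O)[C@H]5O[C@H]5[C@H]3[C@@H]2[C@@H]1C[C@@H]3C(=O)OC | intermediate
20 | allylic alcohol ester: C9=C10, C11–OH cis to H-12, CO2Me on C4 | CCCCCCCC[C@H]1[C@@H]2C=C[C@@H](O)[C@H]3[C@@H]2[C@@H]1C[C@@H]3C(=O)OC | intermediate
21 | hydroxy aldehyde: C11–OH, C3 = CHO on C4 | CCCCCCCC[C@H]1[C@@H]2C=C[C@@H](O)[C@H]3[C@@H]2[C@@H]1C[C@@H]3C=O | intermediate
22 | enone aldehyde: C11=O, C9=C10, C3 = CHO on C4 | CCCCCCCC[C@H]1[C@@H]2C=CC(=O)[C@H]3[C@@H]2[C@@H]1C[C@@H]3C=O | intermediate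
23 | methyl propiolate | C#CC(=O)OC | starting material
24 | (S)-C3 propargylic alcohol, present as its methylzinc alkoxide (drawn as the alcohol) | CCCCCCCC[C@H]1[C@@H]2C=CC(=O)[C@H]3[C@@H]2[C@@H]1C[C@@H]3[C@H](O)C#CC(=O)OC | intermediate (not isolated)
25 | silyl ether ynoate: (S)-C3–OSiMe3, C2≡C1–CO2Me, C11 ketone | CCCCCCCC[C@H]1[C@@H]2C=CC(=O)[C@H]3[C@@H]2[C@@H]1C[C@@H]3[C@H](O[Si](C)(C)C)C#CC(=O)OC | intermediate
26 | tetracyclic vinyl iodide: ring C closed, C2–I, C11–OH, C3–OSiMe3, methyl ester on C1 | CCCCCCCC[C@H]1[C@@H]2C=C[C@]3(O)C(C(=O)OC)=C(I)[C@@H](O[Si](C)(C)C)[C@H]4C[C@H]1[C@H]2[C@@H]43 | intermediate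
27 | tetracyclic methyl ester, C3–OSiMe3, C11–OH | CCCCCCCC[C@H]1[C@@H]2C=C[C@]3(O)C(C(=O)OC)=C[C@@H](O[Si](C)(C)C)[C@H]4C[C@H]1[C@H]2[C@@H]43 | intermediate
28 | CNP0106718.3 | CCCCCCCC[C@H]1[C@@H]2C=C[C@]3(O)C(C(=O)O)=C[C@@H](O)[C@H]4C[C@H]1[C@H]2[C@@H]43 | target

**Count and risks**

Total step count: 18. Longest linear sequence: 18 steps (1 to 28; 3, 7 and 23 are bought).

Steps most likely to fail:

1. Step 16 (the labelled step). What may go wrong: protonation of the allenolate before C1–C11 forms; iodide addition to the ring B enone followed by Michael closure of that enolate onto the ynoate; attack on the wrong face of the C11 ketone (trans B/C fusion). Fallback with known chemistry, from 22 to 27: Nozaki–Hiyama–Kishi addition of methyl (E)-3-iodoacrylate to the aldehyde of 22 (CrCl2, NiCl2 cat., DMSO) should give the hydroxy enoate F1, whose C3 epimers would be separated. Silylation (Me3SiCl, imidazole) should give the silyl ether F2. LiSePh in THF at −78 °C should then add to C2, and the ester enolate so formed should close ring C by aldol addition to the C11 ketone (tandem Michael–aldol, a Morita–Baylis–Hillman surrogate), giving the selenide F3. Oxidation with H2O2/pyridine and syn elimination of the selenoxide towards C1 should give 27.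

2. Step 10. What may go wrong: enolisation at C12 with β-opening of the neighbouring epoxide, or at C8, instead of at the C4 methylene. Fallback without strong base, from 14 to 16: heating 14 with tert-butoxybis(dimethylamino)methane (toluene, 80 °C) should give the enaminone F4, since C4 is the only methylene next to a ketone. Diazo transfer from 4-acetamidobenzenesulfonyl azide (MeCN, rt), with loss of the sulfonyl formamidine, should give 16.

3. Step 6. What may go wrong: slow formation of the first bond to a six-membered ring, crossed cycloaddition, hydrogen abstraction by the enone triplet, or addition to the far face (trans ring fusion). Fallback with a different chromophore, from 9 to 11: kinetic enolisation of 9 (LiN(iPr)2, Me3SiCl, THF, −78 °C) should give the cross-conjugated silyloxy diene F5. Triplet sensitisation of this diene with Ir[dF(CF3)ppy]2(dtbbpy)PF6 under blue light should bring about the [2+2] cycloaddition between C13=C8 and the tethered alkene and leave the silyl enol ether, which is 11 and enters the Pd(OAc)2 oxidation of step 7.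

Further compounds
F1 | step 16 | hydroxy enoate: methyl (E)-4-hydroxybut-2-enoate unit on C4 of the enone tricycle ((R)-carbinol at C3) | CCCCCCCC[C@H]1[C@@H]2C=CC(=O)[C@H]3[C@@H]2[C@@H]1C[C@@H]3[C@H](O)/C=C/C(=O)OC
F2 | step 16 | trimethylsilyl ether of F1 | CCCCCCCC[C@H]1[C@@H]2C=CC(=O)[C@H]3[C@@H]2[C@@H]1C[C@@H]3[C@H](O[Si](C)(C)C)/C=C/C(=O)OC
F3 | step 16 | tetracyclic C2 phenylselenide (ring C closed, C1–C2 saturated, C11–OH, C3–OSiMe3) | CCCCCCCC[C@H]1[C@@H]2C=C[C@]3(O)C(C(=O)OC)C([Se]c5ccccc5)[C@@H](O[Si](C)(C)C)[C@H]4C[C@H]1[C@H]2[C@@H]43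
F4 | step 10 | C4-(dimethylaminomethylene) derivative of 14 (enaminone) | CCCCCCCC[C@H]1[C@@H]2C(=O)[C@H]5O[C@H]5[C@H]3[C@@H]2[C@@H]1CC(=CN(C)C)C3=O
F5 | step 6 | silyloxy diene: (S)-configured 2-(trimethylsilyloxy)cyclohexa-1,3-diene from 9 | CCCCCCCC/C=C/CCC1(OCCO1)[C@@H]2C=CC(O[Si](C)(C)C)=CC2
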